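**Assumptions.** The target is natural (2R,4'R,8'R)-δ-tocopherol. Commercial natural phytol is (2E,7R,11R) and E-rich; any Z isomer is removed by chromatography at the epoxide stage.

## Retrosynthetic overview
1. Last step: remove a benzyl ether from the 6-O-benzyl chroman.
2. The chroman (pyran) ring is closed last, by Pd-catalysed intramolecular C–O coupling of a tertiary alcohol with an aryl bromide. The carbinol C–O bond is never broken, so the C2 configuration is retained.
3. The aryl bromide comes from para-selective bromination of the aryl-alkyl tertiary alcohol. That alcohol comes from Ni-catalysed reductive coupling of a primary alkyl iodide with 3-bromo-5-methylphenyl benzyl ether.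
4. The alkyl iodide comes from a chiral 1,3-diol, made by Red-Al opening of the Sharpless epoxy-alcohol of (7R,11R)-phytol. The AE sets the future C2. Phytol supplies C4' and C8' and the whole side chain.

## Route

**Step 1**
Reactants: 1, (2E,7R,11R)-phytol
Product: 2, [(2R,3R)-3-methyl-3-[(4R,8R)-4,8,12-trimethyltridecyl]oxiran-2-yl]methanol
Conditions: Ti(OiPr)4 (10 mol%), D-(–)-DET (12 mol%), TBHP, 4 Å MS, CH2Cl2, –20 °C
Reagents that add atoms: tert-butyl hydroperoxide, CC(C)(C)OO (supplies the epoxide O)
Why: Sharpless asymmetric epoxidation of an E-trisubstituted allylic alcohol; D-tartrate delivers O to one face and sets the quaternary epoxide carbon (future C2) as R.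

**Step 2**
Reactants: 2
Product: 3, (3R,7R,11R)-3,7,11,15-tetramethylhexadecane-1,3-diol
Conditions: Red-Al, THF, 0 °C to rt
Reagents that add atoms: none (hydride only)
Why: Hydroxyl-directed hydride delivery to C2 (Red-Al opening of a 2,3-epoxy alcohol) cleaves the C2–O bond and leaves the tertiary C3–O bond untouched, so the stereocentre is retained.

**Step 3**
Reactants: 3
Product: 4, (3R,7R,11R)-1-iodo-3,7,11,15-tetramethylhexadecan-3-ol
Conditions: I2, PPh3, imidazole, CH2Cl2, 0 °C to rt
Reagents that add atoms: iodine, II
Why: Appel-type iodination is selective for the unhindered primary alcohol; the tertiary carbinol is not involved, so its configuration is unchanged.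

**Step 4**
Reactants: 5, 3-bromo-5-methylphenol
Product: 6, 1-(benzyloxy)-3-bromo-5-methylbenzene
Conditions: BnBr, K2CO3, DMF, 60 °C
Reagents that add atoms: benzyl bromide, BrCc1ccccc1
Why: Williamson O-benzylation masks the future 6-OH so that it survives the bromination, Pd and Ni steps.

**Step 5**
Reactants: 4 and 6 (1.5 equiv)
Product: 7, (3R,7R,11R)-1-[3-(benzyloxy)-5-methylphenyl]-3,7,11,15-tetramethylhexadecan-3-ol
Conditions: NiBr2·diglyme (10 mol%), dtbbpy (10 mol%), Zn dust, DMA, 60 °C
Reagents that add atoms: none
Why: Ni-catalysed cross-electrophile (reductive) sp3–sp2 coupling joins C1 to the arene (C4–C4a bond) and tolerates the free tertiary OH; no stereocentre is touched.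

**Step 6**
Reactants: 7
Product: 8, (3R,7R,11R)-1-[5-(benzyloxy)-2-bromo-3-methylphenyl]-3,7,11,15-tetramethylhexadecan-3-ol
Conditions: NBS, MeCN, 0 °C to rt, dark
Reagents that add atoms: N-bromosuccinimide, O=C1CCC(=O)N1Br
Why: Electrophilic aromatic bromination goes para to the strongest donor (OBn), at the only position flanked by the methyl and the alkyl chain; this is the future C8a.

**Step 7**
Reactants: 8
Product: 9, (2R,4'R,8'R)-6-(benzyloxy)-δ-tocopherol, i.e. (2R)-6-(benzyloxy)-2,8-dimethyl-2-[(4R,8R)-4,8,12-trimethyltridecyl]chromane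
Conditions: Pd2(dba)3 (2.5 mol%), RockPhos (10 mol%), Cs2CO3, toluene, 100 °C
Reagents that add atoms: none
Why: Buchwald-type intramolecular Pd-catalysed etherification forms the aryl–O bond; the tertiary alkoxide has no α-H to eliminate and its C–O bond is retained, so the C2 configuration is kept.

**Step 8**
Reactants: 9
Product: 10, (2R,4'R,8'R)-δ-tocopherol
Conditions: H2 (1 atm), 10% Pd/C, EtOAc, rt
Reagents that add atoms: none (H2 only)
Why: Hydrogenolysis of the phenolic benzyl ether; the aryl tertiary alkyl ether and all stereocentres are untouched.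

## Compound list
1 | (2E,7R,11R)-phytol | CC(C)CCC[C@@H](C)CCC[C@@H](C)CCC/C(C)=C/CO | starting material
2 | [(2R,3R)-3-methyl-3-[(4R,8R)-4,8,12-trimethyltridecyl]oxiran-2-yl]methanol | OC[C@H]1O[C@]1(C)CCC[C@H](C)CCC[C@H](C)CCCC(C)C | intermediate
3 | (3R,7R,11R)-3,7,11,15-tetramethylhexadecane-1,3-diol | OCC[C@](C)(O)CCC[C@H](C)CCC[C@H](C)CCCC(C)C | intermediate
4 | (3R,7R,11R)-1-iodo-3,7,11,15-tetramethylhexadecan-3-ol | ICC[C@](C)(O)CCC[C@H](C)CCC[C@H](C)CCCC(C)C | intermediate
5 | 3-bromo-5-methylphenol | Cc1cc(O)cc(Br)c1 | starting material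
6 | 1-(benzyloxy)-3-bromo-5-methylbenzene | Cc1cc(Br)cc(OCc2ccccc2)c1 | intermediate
7 | (3R,7R,11R)-1-[3-(benzyloxy)-5-methylphenyl]-3,7,11,15-tetramethylhexadecan-3-ol | Cc1cc(OCc2ccccc2)cc(CC[C@](C)(O)CCC[C@H](C)CCC[C@H](C)CCCC(C)C)c1 | intermediate
8 | (3R,7R,11R)-1-[5-(benzyloxy)-2-bromo-3-methylphenyl]-3,7,11,15-tetramethylhexadecan-3-ol | Cc1cc(OCc2ccccc2)cc(CC[C@](C)(O)CCC[C@H](C)CCC[C@H](C)CCCC(C)C)c1Br | intermediate
9 | (2R,4'R,8'R)-6-(benzyloxy)-δ-tocopherol | Cc1cc(OCc2ccccc2)cc2c1O[C@](C)(CCC[C@H](C)CCC[C@H](C)CCCC(C)C)CC2 | intermediate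
10 | (2R,4'R,8'R)-δ-tocopherol | Cc1cc(O)cc2c1O[C@](C)(CCC[C@H](C)CCC[C@H](C)CCCC(C)C)CC2 | target

## Totals
Total steps: 8. Longest linear sequence: 7 (1 → 2 → 3 → 4 → 7 → 8 → 9 → 10; step 4, the benzylation, is a parallel branch).

## Three steps most likely to fail
1. **Step 7 (hindered C–O coupling):** the aryl bromide is di-ortho-substituted and the alcohol is tertiary. Fallback: convert 8 to the aryl boronic ester by Miyaura borylation, then close the ring by Cu(OAc)2-mediated Chan–Lam etherification. This uses a different mechanism and still retains the carbinol C–O bond.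
2. **Step 5 (Ni cross-electrophile coupling of a hindered γ-hydroxy primary iodide):** homocoupling or reduction of the iodide may compete. Fallback: reverse the polarity. Make the alkylzinc from 4 (with the tertiary OH as its TES ether), do a Negishi coupling with 6 using Pd-PEPPSI, then remove the TES group.
3. **Step 6 (regioselective para-bromination):** the ring is a 1,3,5-trisubstituted arene with three activated positions, so ortho isomers may form. Fallback: skip bromination and Pd, and close the ring on 7 directly by hypervalent-iodine (PIFA/BF3) oxidative intramolecular C–H alkoxylation of the electron-rich arene.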